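## Retrosynthetic overview

1. Labdane numbering is used: ring A = C1–C2–C3–C4(Me2)–C5–C10(Me); ring B = C5–C6(OH)–C7(=O)–C8(Me)=C9–C10; side chain C11–C16 (C13 carbinol, C15 lactone carbonyl, C16 OCH2). The lactone is opened to an allyl arm (ozonolysis, lactol oxidation), and the C9–C11 bond is cut by a Stork–Danheiser addition of a C11–C16 Grignard fragment (C13 from a Sharpless epoxidation) to a ring-B vinylogous ester.
2. The 6β-hydroxy-7-oxo-8-ene unit is traced to a 6-hydroxy-7,9-dione. The enabling feature: in ring B, C10 is the α-carbon of the C9 carbonyl, C5 is the β-carbon of the C7 carbonyl and C8 lies between both carbonyls, while ring A carries no functional group, so C2–C3 can come from an olefination.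
3. Key disconnection: C2–C3 (Wittig) and C5–C10 (Michael) in one cascade that ends with a C7–C8 Dieckmann closure. It unites a phosphonium ylide, made in the same flask from pentan-3-one and ethenyl(triphenyl)phosphonium bromide (C1–C10 bond), with a neopentyl aldehyde carrying a chiral 5-alkylidene-1,3-dioxolan-4-one (a masked α-hydroxyacrylate).
4. Ring order: rings A and B in the same operation (A on C5–C10 formation, B on C7–C8 formation); the lactone ring last.

Key step: step 6

Remark (assumption): the spiro-epimer of the menthone glycolate with the ring ether oxygen axial is taken to shield the alkylidene face on the side of its isopropyl-bearing carbon, and the Michael closure is taken to be trans-selective; because C5 is re-equilibrated at step 8, a reversal of either sense would change only which auxiliary stereoisomer is used.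

## Route

Step 1
Reactants: 1 glycolic acid; 2 menthone (enantiomer giving the drawn configuration of 16 in step 6)
Product: 3 9-methyl-6-(propan-2-yl)-1,4-dioxaspiro[4.5]decan-2-one
Conditions: TsOH (cat.), toluene, reflux, Dean–Stark; chromatographic separation of the spiro-epimers
Reagents that add atoms: none
Why: Acid-catalysed acetalisation of the ketone by the α-hydroxy acid gives the spiro 1,3-dioxolan-4-one (a menthone-derived chiral glycolate); the spiro centre forms as two epimers, of which the epimer with the ring ether oxygen axial is isolated.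

Step 2
Reactants: 4 2,2-dimethylpropane-1,3-diol
Product: 5 2,2-dimethyl-3-[(triethylsilyl)oxy]propan-1-ol
Conditions: NaH (1.0 equiv), THF, 0 °C; Et3SiCl (1.0 equiv)
Reagents that add atoms: chlorotriethylsilane, CC[Si](Cl)(CC)CC
Why: Monosilylation of the symmetrical diol through its sparingly soluble mono-alkoxide should give the mono-ether selectively; no stereocenter.

Step 3
Reactants: 5 2,2-dimethyl-3-[(triethylsilyl)oxy]propan-1-ol
Product: 6 2,2-dimethyl-3-[(triethylsilyl)oxy]propanal
Conditions: Dess–Martin periodinane, pyridine, CH2Cl2, 0 to 25 °C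
Reagents that add atoms: none
Why: Buffered Dess–Martin oxidation of the primary alcohol gives the non-enolisable aldehyde and leaves the silyl ether intact.

Step 4
Reactants: 3 9-methyl-6-(propan-2-yl)-1,4-dioxaspiro[4.5]decan-2-one; 6 2,2-dimethyl-3-[(triethylsilyl)oxy]propanal
Product: 9 (3Z)-3-{2,2-dimethyl-3-[(triethylsilyl)oxy]propylidene}-9-methyl-6-(propan-2-yl)-1,4-dioxaspiro[4.5]decan-2-one, via aldol adduct 7 (not isolated), via mesylate 8 (not isolated)
Conditions: LiN(iPr)2, THF, −78 °C; 6; MeSO2Cl, −78 to 0 °C; DBU, 25 °C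
Reagents that add atoms: none
Why: Aldol addition of the dioxolanone lithium enolate to the aldehyde, mesylation and E1cB elimination (aldol condensation) should give the exocyclic alkene, the Z isomer (alkyl group cis to the ring oxygen) being the less strained one; the carbinol centres of 7 and 8 are destroyed again.

Step 5
Reactants: 9 (3Z)-3-{2,2-dimethyl-3-[(triethylsilyl)oxy]propylidene}-9-methyl-6-(propan-2-yl)-1,4-dioxaspiro[4.5]decan-2-one
Product: 10 (3Z)-2,2-dimethyl-3-[9-methyl-2-oxo-6-(propan-2-yl)-1,4-dioxaspiro[4.5]decan-3-ylidene]propanal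
Conditions: (COCl)2, Me2SO, CH2Cl2, −78 to −30 °C; Et3N
Reagents that add atoms: none
Why: Primary triethylsilyl ethers are oxidised directly to aldehydes under Swern conditions (silyl cleavage by the chlorosulfonium salt, then Swern oxidation), and the acylal lactone and the trisubstituted alkene should be inert.

Step 6
Reactants: 11 pentan-3-one; 12 ethenyl(triphenyl)phosphonium bromide; 10 (3Z)-2,2-dimethyl-3-[9-methyl-2-oxo-6-(propan-2-yl)-1,4-dioxaspiro[4.5]decan-3-ylidene]propanal
Product: 16 (4aS,8aS)-4-hydroxy-2,5,5,8a-tetramethyl-4a,5,8,8a-tetrahydronaphthalene-1,3(2H,4H)-dione, via phosphonium ylide 13 (not isolated), via Wittig diene 14 (not isolated), via Michael adduct 15 (not isolated)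
Conditions: 11, KN(SiMe3)2 (1.0 equiv), THF, −78 °C; 12 (1.0 equiv, finely powdered), −78 to 0 °C; 10, −78 to −20 °C; KOtBu (2.5 equiv), tBuOH/THF (0.02 M), 0 to 25 °C; 1 M HCl work-up; removal of any cis-fused isomer by chromatography
Reagents that add atoms: none
Why: The potassium enolate of 11 adds to the vinylphosphonium salt 12 (Schweizer-type conjugate addition, new C1–C10 bond) to give the non-stabilised ylide 13, whose lithium-free Wittig olefination with the neopentyl aldehyde 10 should give the (Z)-alkene 14 (new C2–C3 bond), the cis geometry and the gem-dimethyl group holding the ketone next to the alkylidene dioxolanone. Under equilibrating KOtBu/tBuOH the more substituted (C10) enolate then adds 6-exo-trig to C5 (new C5–C10 bond, ring A), and the C8 enolate of 15 acylates on the lactone carbonyl in a 6-exo-trig Dieckmann closure of ring B, the tetrahedral intermediate collapsing with loss of menthone to free the C6 hydroxyl and give the irreversibly deprotonated 1,3-dione. Closest known reactions are the three-component union of a nucleophile, a vinylphosphonium salt and an aldehyde, tandem Wittig–Michael cyclisations, Michael additions to 5-alkylidene-1,3-dioxolan-4-ones and the Michael–Claisen annulation of ketones with acrylates to cyclohexane-1,3-diones. C5 is set by attack anti to the shielded face of the spiro-menthyl acetal, and C10 by a chair-like, potassium-bridged transition state with the acyl group and the acceptor chain pseudo-equatorial (trans), after which the quaternary centre is fixed; C6 and C8 stay epimerisable and are dealt with in steps 8 to 10 and 16. The step needs mono-addition of the enolate to 12 (one equivalent of each at low temperature, the ylide being too weak a base to enolise the ketone), the ylide to react with the aldehyde and not with the ketone or the acrylate (low temperature, non-stabilised ylide), the Michael step to go through C10 and not C8 (only C10 reaches C5 through a six-membered transition state), and C- over O-acylation (the β-diketone enolate is the thermodynamic sink).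

Step 7
Reactants: 16 (4aS,8aS)-4-hydroxy-2,5,5,8a-tetramethyl-4a,5,8,8a-tetrahydronaphthalene-1,3(2H,4H)-dione
Product: 17 (4aS,8aS)-4-hydroxy-2,5,5,8a-tetramethylhexahydronaphthalene-1,3(2H,4H)-dione
Conditions: H2 (1 atm), Pd/C, EtOAc, 25 °C
Reagents that add atoms: none
Why: Heterogeneous hydrogenation should saturate only the unhindered cis-disubstituted ring-A alkene, the enolised 1,3-dione being inert; no stereocenter is created.

Step 8
Reactants: 17 (4aS,8aS)-4-hydroxy-2,5,5,8a-tetramethylhexahydronaphthalene-1,3(2H,4H)-dione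
Product: 18 (4aS,8aS)-3-hydroxy-2,5,5,8a-tetramethyl-4a,5,6,7,8,8a-hexahydronaphthalene-1,4-dione
Conditions: Cu(OAc)2 (2.2 equiv), 80% aq AcOH, 60 °C
Reagents that add atoms: none
Why: Copper acetate oxidation of an α-hydroxy ketone to the 1,2-dicarbonyl compound (benzoin-to-benzil type) should give the triketone, which rests as the C7 enol flanked by the C6 and C9 carbonyls; the C5 hydrogen, now α to the C6 carbonyl, equilibrates under the acidic conditions to the more stable trans ring fusion (5S).

Step 9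
Reactants: 18 (4aS,8aS)-3-hydroxy-2,5,5,8a-tetramethyl-4a,5,6,7,8,8a-hexahydronaphthalene-1,4-dione
Product: 19 (4aS,8aS)-3-methoxy-2,5,5,8a-tetramethyl-4a,5,6,7,8,8a-hexahydronaphthalene-1,4-dione
Conditions: Me3SiCHN2, MeOH/toluene, 0 °C
Reagents that add atoms: (trimethylsilyl)diazomethane, C[Si](C)(C)C=[N+]=[N-]
Why: The strongly acidic enol (a vinylogous acid) should be O-methylated cleanly by the diazomethane equivalent, and since C7 carries the only hydroxyl the regiochemistry of the vinylogous ester is fixed.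

Step 10
Reactants: 19 (4aS,8aS)-3-methoxy-2,5,5,8a-tetramethyl-4a,5,6,7,8,8a-hexahydronaphthalene-1,4-dione
Product: 20 (4S,4aS,8aS)-4-hydroxy-3-methoxy-2,5,5,8a-tetramethyl-4a,5,6,7,8,8a-hexahydronaphthalen-1(4H)-one
Conditions: NaBH4, CeCl3·7H2O, MeOH/CH2Cl2, −78 °C
Reagents that add atoms: none
Why: Luche 1,2-reduction should attack only the C6 carbonyl, because the C9 carbonyl is a vinylogous ester carbonyl next to the quaternary C10; hydride comes from the α face, the β face being blocked by the axial methyl groups on C4 and C10, which sets the axial 6β-hydroxyl (6S).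

Step 11
Reactants: 21 prop-2-yn-1-ol
Product: 22 2-methylidenepent-4-en-1-ol
Conditions: allylMgBr (2.5 equiv), Et2O, 0 °C to reflux; aq NH4Cl
Reagents that add atoms: allylmagnesium bromide, C=CC[Mg]Br
Why: Alkoxide-directed carbomagnesiation of propargyl alcohol places the allyl group on the internal carbon and gives the 2-substituted allylic alcohol after protonation; no stereocenter.

Step 12
Reactants: 22 2-methylidenepent-4-en-1-ol
Product: 23 [(2R)-2-(prop-2-en-1-yl)oxiran-2-yl]methanol
Conditions: Ti(OiPr)4 (10 mol %), D-(−)-diethyl tartrate (12 mol %), tBuOOH, 4 Å molecular sieves, CH2Cl2, −20 °C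
Reagents that add atoms: tert-butyl hydroperoxide, CC(C)(C)OO
Why: Sharpless asymmetric epoxidation of the 2-substituted allylic alcohol; the D-(−)-tartrate catalyst should deliver oxygen to the face that gives the (R)-epoxide (C13), and the isolated terminal alkene is not touched.

Step 13
Reactants: 23 [(2R)-2-(prop-2-en-1-yl)oxiran-2-yl]methanol
Product: 25 (2S)-2-(prop-2-en-1-yl)butane-1,2,4-triol, via silane diol 24 (not isolated)
Conditions: (iPrO)Me2SiCH2MgCl (2.5 equiv), CuI (10 mol %), THF, −30 to 0 °C; then KF, KHCO3, 30% H2O2, THF/MeOH, 25 °C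
Reagents that add atoms: [dimethyl(propan-2-yloxy)silyl]methylmagnesium chloride, CC(C)O[Si](C)(C)C[Mg]Cl; hydrogen peroxide, OO
Why: Copper-catalysed opening of the epoxide at its CH2 terminus by the Tamao hydroxymethyl-anion reagent, then Tamao–Fleming oxidation of the C–Si bond, adds the C11 carbinol; the quaternary C13 is not involved (a Payne rearrangement of this 2,2-disubstituted glycidol is degenerate and does not erode it).

Step 14
Reactants: 25 (2S)-2-(prop-2-en-1-yl)butane-1,2,4-triol
Product: 26 2-[(4S)-2,2-dimethyl-4-(prop-2-en-1-yl)-1,3-dioxolan-4-yl]ethan-1-ol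
Conditions: Me2C(OMe)2, pyridinium p-toluenesulfonate (cat.), CH2Cl2, 25 °C
Reagents that add atoms: 2,2-dimethoxypropane, COC(C)(C)OC
Why: Acetonide formation is thermodynamically selective for the five-membered dioxolane of the 1,2-diol and leaves the primary C11 hydroxyl free.

Step 15
Reactants: 26 2-[(4S)-2,2-dimethyl-4-(prop-2-en-1-yl)-1,3-dioxolan-4-yl]ethan-1-ol
Product: 27 (4S)-4-(2-iodoethyl)-2,2-dimethyl-4-(prop-2-en-1-yl)-1,3-dioxolane
Conditions: I2, PPh3, imidazole, CH2Cl2, 0 °C
Reagents that add atoms: iodine, II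
Why: Appel-type iodination of the primary alcohol under neutral conditions spares the acetonide and the stereocenter.

Step 16
Reactants: 20 (4S,4aS,8aS)-4-hydroxy-3-methoxy-2,5,5,8a-tetramethyl-4a,5,6,7,8,8a-hexahydronaphthalen-1(4H)-one; 27 (4S)-4-(2-iodoethyl)-2,2-dimethyl-4-(prop-2-en-1-yl)-1,3-dioxolane
Product: 30 (1S,4aS,8aS)-1-hydroxy-4-[(3R)-3-hydroxy-3-(hydroxymethyl)hex-5-en-1-yl]-3,4a,8,8-tetramethyl-4a,5,6,7,8,8a-hexahydronaphthalen-2(1H)-one, via Grignard reagent 28 (not isolated), via carbinol adduct 29 (not isolated)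
Conditions: 27, Mg, THF, 25 °C; 20, iPrMgCl (1.0 equiv), THF, −78 °C; then 28 (1.5 equiv), CeCl3, −78 to 0 °C; 1 M HCl, THF, 25 °C
Reagents that add atoms: water, O
Why: Stork–Danheiser sequence: 1,2-addition of the cerium-modified Grignard reagent to the C9 carbonyl of the vinylogous ester, then acid hydrolysis of the enol ether and loss of the tertiary allylic hydroxyl, moves the enone to C7=O/C8=C9 with the side chain on C9 while the same acid removes the acetonide; a 5-hexenyl Grignard reagent, unlike the lithium reagent, does not cyclise, and the C6 alkoxide formed first by iPrMgCl is a spectator.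

Step 17
Reactants: 30 (1S,4aS,8aS)-1-hydroxy-4-[(3R)-3-hydroxy-3-(hydroxymethyl)hex-5-en-1-yl]-3,4a,8,8-tetramethyl-4a,5,6,7,8,8a-hexahydronaphthalen-2(1H)-one
Product: 32 (1S,4aS,8aS)-4-{2-[(3R)-3,5-dihydroxyoxolan-3-yl]ethyl}-1-hydroxy-3,4a,8,8-tetramethyl-4a,5,6,7,8,8a-hexahydronaphthalen-2(1H)-one, via hydroxy aldehyde 31 (not isolated)
Conditions: O3 (1.0 equiv, titrated CH2Cl2 solution), CH2Cl2/MeOH, −78 °C; Me2S
Reagents that add atoms: ozone, [O-][O+]=O
Why: Ozone should cleave the electron-rich monosubstituted alkene much faster than the hindered, electron-poor tetrasubstituted enone, and the resulting aldehyde closes onto the C16 hydroxyl to the five-membered lactol.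

Step 18
Reactants: 32 (1S,4aS,8aS)-4-{2-[(3R)-3,5-dihydroxyoxolan-3-yl]ethyl}-1-hydroxy-3,4a,8,8-tetramethyl-4a,5,6,7,8,8a-hexahydronaphthalen-2(1H)-one
Product: 33 (1S,4aS,8aS)-1-hydroxy-4-{2-[(3R)-3-hydroxy-5-oxooxolan-3-yl]ethyl}-3,4a,8,8-tetramethyl-4a,5,6,7,8,8a-hexahydronaphthalen-2(1H)-one
Conditions: TEMPO (10 mol %), PhI(OAc)2, CH2Cl2, 25 °C
Reagents that add atoms: none
Why: Oxoammonium (TEMPO) oxidation should convert the lactol to the γ-lactone far faster than it attacks the hindered axial C6 hydroxyl or the tertiary C13 hydroxyl, completing the target without touching a stereocenter.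

## Compound list

1 | glycolic acid | OCC(=O)O | starting material
2 | menthone, trans-5-methyl-2-(propan-2-yl)cyclohexan-1-one (one enantiomer; the structures of 2, 3, 7–10, 14 and 15 do not show its hand) | CC(C)C1CCC(C)CC1=O | starting material
3 | 9-methyl-6-(propan-2-yl)-1,4-dioxaspiro[4.5]decan-2-one (methyl and isopropyl trans, ring ether oxygen axial) | O=C1COC2(O1)CC(C)CCC2C(C)C | intermediate
4 | 2,2-dimethylpropane-1,3-diol | OCC(C)(C)CO | starting material
5 | 2,2-dimethyl-3-[(triethylsilyl)oxy]propan-1-ol | CC[Si](CC)(CC)OCC(C)(C)CO | intermediate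
6 | 2,2-dimethyl-3-[(triethylsilyl)oxy]propanal | CC[Si](CC)(CC)OCC(C)(C)C=O | intermediate
7 | 3-{1-hydroxy-2,2-dimethyl-3-[(triethylsilyl)oxy]propyl}-9-methyl-6-(propan-2-yl)-1,4-dioxaspiro[4.5]decan-2-one (aldol adduct, carbinol epimers) | O=C1C(C(O)C(C)(C)CO[Si](CC)(CC)CC)OC2(O1)CC(C)CCC2C(C)C | intermediate
8 | methanesulfonate of 7 | O=C1C(C(OS(C)(=O)=O)C(C)(C)CO[Si](CC)(CC)CC)OC2(O1)CC(C)CCC2C(C)C | intermediate
9 | (3Z)-3-{2,2-dimethyl-3-[(triethylsilyl)oxy]propylidene}-9-methyl-6-(propan-2-yl)-1,4-dioxaspiro[4.5]decan-2-one | O=C1/C(=C/C(C)(C)CO[Si](CC)(CC)CC)OC2(O1)CC(C)CCC2C(C)C | intermediate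
10 | (3Z)-2,2-dimethyl-3-[9-methyl-2-oxo-6-(propan-2-yl)-1,4-dioxaspiro[4.5]decan-3-ylidene]propanal | O=C1/C(=C/C(C)(C)C=O)OC2(O1)CC(C)CCC2C(C)C | intermediate
11 | pentan-3-one | CCC(=O)CC | starting material
12 | ethenyl(triphenyl)phosphonium bromide | C=C[P+](c1ccccc1)(c1ccccc1)c1ccccc1.[Br-] | starting material
13 | 4-methyl-6-(triphenyl-λ5-phosphanylidene)hexan-3-one (ylide, racemic) | CCC(=O)C(C)CC=P(c1ccccc1)(c1ccccc1)c1ccccc1 | intermediate
14 | (3Z)-9-methyl-6-(propan-2-yl)-3-[(3Z)-2,2,6-trimethyl-7-oxonon-3-en-1-ylidene]-1,4-dioxaspiro[4.5]decan-2-one (Wittig diene, C6' epimers) | O=C1/C(=C/C(C)(C)/C=C\CC(C)C(=O)CC)OC2(O1)CC(C)CCC2C(C)C | intermediate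
15 | 9-methyl-6-(propan-2-yl)-3-[(1S,6S)-2,2,6-trimethyl-6-propanoylcyclohex-3-en-1-yl]-1,4-dioxaspiro[4.5]decan-2-one (Michael adduct, C3 epimers) | CCC(=O)[C@@]2(C)CC=CC(C)(C)[C@@H]2C1OC3(OC1=O)CC(C)CCC3C(C)C | intermediate
16 | (4aS,8aS)-4-hydroxy-2,5,5,8a-tetramethyl-4a,5,8,8a-tetrahydronaphthalene-1,3(2H,4H)-dione (C2/C4 epimers, enolised) | CC1C(=O)[C@@]2(C)CC=CC(C)(C)[C@@H]2C(O)C1=O | intermediate
17 | (4aS,8aS)-4-hydroxy-2,5,5,8a-tetramethylhexahydronaphthalene-1,3(2H,4H)-dione (C2/C4 epimers, enolised) | CC1C(=O)[C@@]2(C)CCCC(C)(C)[C@@H]2C(O)C1=O | intermediate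
18 | (4aS,8aS)-3-hydroxy-2,5,5,8a-tetramethyl-4a,5,6,7,8,8a-hexahydronaphthalene-1,4-dione | OC1=C(C)C(=O)[C@@]2(C)CCCC(C)(C)[C@@H]2C1=O | intermediate
19 | (4aS,8aS)-3-methoxy-2,5,5,8a-tetramethyl-4a,5,6,7,8,8a-hexahydronaphthalene-1,4-dione | COC1=C(C)C(=O)[C@@]2(C)CCCC(C)(C)[C@@H]2C1=O | intermediate
20 | (4S,4aS,8aS)-4-hydroxy-3-methoxy-2,5,5,8a-tetramethyl-4a,5,6,7,8,8a-hexahydronaphthalen-1(4H)-one | COC1=C(C)C(=O)[C@@]2(C)CCCC(C)(C)[C@@H]2[C@@H]1O | intermediate
21 | prop-2-yn-1-ol | OCC#C | starting material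
22 | 2-methylidenepent-4-en-1-ol | C=C(CO)CC=C | intermediate
23 | [(2R)-2-(prop-2-en-1-yl)oxiran-2-yl]methanol | OC[C@]1(CC=C)CO1 | intermediate
24 | (2S)-4-[dimethyl(propan-2-yloxy)silyl]-2-(prop-2-en-1-yl)butane-1,2-diol | OC[C@](O)(CC=C)CC[Si](C)(C)OC(C)C | intermediate
25 | (2S)-2-(prop-2-en-1-yl)butane-1,2,4-triol | OC[C@](O)(CC=C)CCO | intermediate
26 | 2-[(4S)-2,2-dimethyl-4-(prop-2-en-1-yl)-1,3-dioxolan-4-yl]ethan-1-ol | OCC[C@@]1(CC=C)COC(C)(C)O1 | intermediate
27 | (4S)-4-(2-iodoethyl)-2,2-dimethyl-4-(prop-2-en-1-yl)-1,3-dioxolane | ICC[C@@]1(CC=C)COC(C)(C)O1 | intermediate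
28 | {2-[(4S)-2,2-dimethyl-4-(prop-2-en-1-yl)-1,3-dioxolan-4-yl]ethyl}magnesium iodide | I[Mg]CC[C@@]1(CC=C)COC(C)(C)O1 | intermediate
29 | (4S,4aS,8aS)-1-{2-[(4R)-2,2-dimethyl-4-(prop-2-en-1-yl)-1,3-dioxolan-4-yl]ethyl}-3-methoxy-2,5,5,8a-tetramethyl-1,4,4a,5,6,7,8,8a-octahydronaphthalene-1,4-diol (C1 epimers) | COC1=C(C)C(O)(CC[C@@]3(CC=C)COC(C)(C)O3)[C@@]2(C)CCCC(C)(C)[C@@H]2[C@@H]1O | intermediate
30 | (1S,4aS,8aS)-1-hydroxy-4-[(3R)-3-hydroxy-3-(hydroxymethyl)hex-5-en-1-yl]-3,4a,8,8-tetramethyl-4a,5,6,7,8,8a-hexahydronaphthalen-2(1H)-one | CC1=C(CC[C@](O)(CO)CC=C)[C@@]2(C)CCCC(C)(C)[C@@H]2[C@H](O)C1=O | intermediate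
31 | (3R)-3-hydroxy-3-(hydroxymethyl)-5-[(4S,4aS,8aS)-4-hydroxy-2,5,5,8a-tetramethyl-3-oxo-3,4,4a,5,6,7,8,8a-octahydronaphthalen-1-yl]pentanal | CC1=C(CC[C@](O)(CO)CC=O)[C@@]2(C)CCCC(C)(C)[C@@H]2[C@H](O)C1=O | intermediate
32 | (1S,4aS,8aS)-4-{2-[(3R)-3,5-dihydroxyoxolan-3-yl]ethyl}-1-hydroxy-3,4a,8,8-tetramethyl-4a,5,6,7,8,8a-hexahydronaphthalen-2(1H)-one (lactol, anomers) | CC1=C(CC[C@]2(O)COC(O)C2)[C@@]2(C)CCCC(C)(C)[C@@H]2[C@H](O)C1=O | intermediate
33 | (1S,4aS,8aS)-1-hydroxy-4-{2-[(3R)-3-hydroxy-5-oxooxolan-3-yl]ethyl}-3,4a,8,8-tetramethyl-4a,5,6,7,8,8a-hexahydronaphthalen-2(1H)-one (CNP0324736.1) | CC1=C(CC[C@]2(O)COC(=O)C2)[C@@]2(C)CCCC(C)(C)[C@@H]2[C@H](O)C1=O | target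

## Step count and risks

Total step count: 18. Longest linear sequence: 12 steps (steps 2, 3, 4, 5, 6, 7, 8, 9, 10, 16, 17, 18).

The three steps most likely to fail:

Step 6. What may go wrong: loss of absolute stereocontrol, because the auxiliary may bias the face of the exocyclic C5 only weakly or the Michael closure may give mixed ring fusion, so that after the C5 equilibration of step 8 compound 18 is obtained in low enantiomeric purity. Fallback (classical resolution in place of auxiliary control): it sets out from scalemic 18, a strongly acidic enol. 18 is combined with 1-phenylethylamine (enantiomer chosen to precipitate the (4aS,8aS) enol) in EtOAc/iPrOH and the less soluble diastereomeric salt, 1-phenylethan-1-aminium (4aS,8aS)-3,5,5,8a-tetramethyl-1,4-dioxo-1,4,4a,5,6,7,8,8a-octahydronaphthalen-2-olate F1, is crystallised to constant rotation. Acidification with 1 M HCl returns enantiopure 18, where the route is rejoined.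

Step 16. What may go wrong: the Grignard reagent may fail to add to the C9 carbonyl, which is flanked by the quaternary C10 and the substituted C8, giving deprotonation or recovered ketone instead of 1,2-addition. Fallback (1,4-addition and re-oxidation in place of 1,2-addition and transposition): it sets out from 20. Reduction of the C9 carbonyl with iBu2AlH (CH2Cl2, −78 °C) and work-up with 1 M HCl gives the transposed enone lacking the side chain, (1S,4aR,8aS)-1-hydroxy-3,4a,8,8-tetramethyl-4a,5,6,7,8,8a-hexahydronaphthalen-2(1H)-one F2. Copper-catalysed (CuBr·SMe2) conjugate addition of Grignard reagent 28 at C9 in the presence of Me3SiCl/Et3N, which also silylates the C6 hydroxyl, gives the bis-silylated enol ether adduct F3. Oxidation of the silyl enol ether (DDQ, 2,4,6-collidine, or Pd(OAc)2 in MeCN) regenerates the tetrasubstituted enone as the O-silylated acetonide F4. 1 M HCl in THF removes the silyl ether and the acetonide and gives 30, where the route is rejoined.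

Step 8. What may go wrong: over-oxidation, in which the copper salt attacks the enolised 1,3-dione (hydroxylation at C8 or C–C cleavage) instead of only dehydrogenating the α-ketol. Fallback (methylation before oxidation): it sets out from 17. O-methylation with Me3SiCHN2 should occur at the less hindered C7 oxygen and give the hydroxy vinylogous ester (4aS,8aS)-4-hydroxy-3-methoxy-2,5,5,8a-tetramethyl-4a,5,6,7,8,8a-hexahydronaphthalen-1(4H)-one F5. Buffered Dess–Martin oxidation of its allylic-type C6 hydroxyl, followed by DBU (cat.) to equilibrate C5 to the trans ring fusion, gives 19, where the route is rejoined.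

Further compounds
F1 | step 6 | 1-phenylethan-1-aminium (4aS,8aS)-3,5,5,8a-tetramethyl-1,4-dioxo-1,4,4a,5,6,7,8,8a-octahydronaphthalen-2-olate (the structure does not show the hand of the amine) | CC([NH3+])c1ccccc1.[O-]C1=C(C)C(=O)[C@@]2(C)CCCC(C)(C)[C@@H]2C1=O
F2 | step 16 | (1S,4aR,8aS)-1-hydroxy-3,4a,8,8-tetramethyl-4a,5,6,7,8,8a-hexahydronaphthalen-2(1H)-one | CC1=C[C@@]2(C)CCCC(C)(C)[C@@H]2[C@H](O)C1=O
F3 | step 16 | (4R)-2,2-dimethyl-4-(prop-2-en-1-yl)-4-{2-[(4S,4aS,8aR)-2,5,5,8a-tetramethyl-3,4-bis[(trimethylsilyl)oxy]-1,4,4a,5,6,7,8,8a-octahydronaphthalen-1-yl]ethyl}-1,3-dioxolane (C1 epimers) | C[Si](C)(C)OC1=C(C)C(CC[C@@]3(CC=C)COC(C)(C)O3)[C@@]2(C)CCCC(C)(C)[C@@H]2[C@@H]1O[Si](C)(C)C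
F4 | step 16 | (1S,4aS,8aS)-4-{2-[(4R)-2,2-dimethyl-4-(prop-2-en-1-yl)-1,3-dioxolan-4-yl]ethyl}-3,4a,8,8-tetramethyl-1-[(trimethylsilyl)oxy]-4a,5,6,7,8,8a-hexahydronaphthalen-2(1H)-one | CC1=C(CC[C@@]3(CC=C)COC(C)(C)O3)[C@@]2(C)CCCC(C)(C)[C@@H]2[C@H](O[Si](C)(C)C)C1=O
F5 | step 8 | (4aS,8aS)-4-hydroxy-3-methoxy-2,5,5,8a-tetramethyl-4a,5,6,7,8,8a-hexahydronaphthalen-1(4H)-one (C4 epimers) | COC1=C(C)C(=O)[C@@]2(C)CCCC(C)(C)[C@@H]2C1O
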